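**Plan**

1. Retrosynthesis: the side-chain acid is tied back to O5 as a six-membered aryl lactone (ring C, absent from the target). Ring C is cut at the bond from C6 of the benzene ring (ring A) to the benzylic CH and at the acyl–O5 bond, giving an 8-prenyl chromanone phenol and (E)-oct-2-enal. The C8–prenyl bond goes back to an O5 prenyl ether, the pyranone ring (ring B) is cut at O1–C2 to an o-tigloylphenol, and the aryl–acyl bond to 1,3,5-trimethoxybenzene and tigloyl chloride.
2. Forward order: acylation, ring B by oxa-Michael closure, prenyl from O5 to C8 by Claisen–Cope shift, ring C by carbene-catalysed annulation (the fragment union), lactone opening.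
3. Enabling feature: on ring A the only unsubstituted carbon (C6) lies ortho to the only free hydroxyl (C5–OH), and the target's carboxyl sits exactly one six-membered ring away from O5. A C6 attack of the phenoxide on an unsaturated acyl azolium can therefore be closed, and driven, by lactonisation onto O5.
4. Stereochemistry: C2 from a quinine-controlled oxa-Michael addition, C3 by thermodynamic equilibration to trans, the benzylic centre from the chiral triazolium catalyst of the annulation.

Key step: step 7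

Remark: the sense of induction of the two chiral catalysts (quinine in step 3, the triazolium salt in step 7) is assigned by analogy with the closest substrates; quinidine and the (5aR,10bS) salt would be used instead if a first run showed the opposite sense.

**Route**

Step 1
Reactants: 1 1,3,5-trimethoxybenzene; 2 tigloyl chloride [(E)-2-methylbut-2-enoyl chloride]
Product: 3 (E)-2-methyl-1-(2,4,6-trimethoxyphenyl)but-2-en-1-one
Conditions: AlCl3 (1.1 equiv), CH2Cl2, 0 °C
Reagents that add atoms: none
Why: Friedel–Crafts acylation of the symmetrical, strongly activated arene can give only one regioisomer, and the low temperature should keep the aryl vinyl ketone from Nazarov closure.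

Step 2
Reactants: 3 (E)-2-methyl-1-(2,4,6-trimethoxyphenyl)but-2-en-1-one
Product: 4 (E)-1-(2-hydroxy-4,6-dimethoxyphenyl)-2-methylbut-2-en-1-one
Conditions: BCl3 (1.2 equiv), CH2Cl2, −78 → 0 °C; aq. NaHCO3
Reagents that add atoms: none
Why: Chelation-directed ether cleavage, in which BCl3 bound to the ketone removes only a methyl group ortho to it; the two ortho groups are equivalent and the boron chelate formed should protect the second one.

Step 3
Reactants: 4 (E)-1-(2-hydroxy-4,6-dimethoxyphenyl)-2-methylbut-2-en-1-one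
Product: 6 (2R,3R)-5,7-dimethoxy-2,3-dimethylchroman-4-one, via cis-chromanone 5 (not isolated)
Conditions: (−)-quinine (0.1 equiv), PhCl, 15 °C; then p-TsOH·H2O (0.5 equiv), 60 °C
Reagents that add atoms: none
Why: Cinchona-alkaloid-catalysed intramolecular oxa-Michael addition (6-endo-trig) within a quininium phenoxide ion pair should set C2 as (R), and acid-catalysed enolisation then equilibrates the epimerisable C3 towards the more stable trans (2R,3R) isomer with both methyl groups equatorial, without opening ring B; any residual cis isomer is separated and resubjected.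

Step 4
Reactants: 6 (2R,3R)-5,7-dimethoxy-2,3-dimethylchroman-4-one
Product: 7 (2R,3R)-5-hydroxy-7-methoxy-2,3-dimethylchroman-4-one
Conditions: BCl3 (1.5 equiv), CH2Cl2, −78 → 0 °C; H2O
Reagents that add atoms: none
Why: Chelation-directed demethylation cleaves the 5-methoxy group peri to the C4 ketone, while the 7-methoxy group cannot chelate and should stay.

Step 5
Reactants: 7 (2R,3R)-5-hydroxy-7-methoxy-2,3-dimethylchroman-4-one; 8 3-methylbut-2-en-1-ol
Product: 9 (2R,3R)-7-methoxy-2,3-dimethyl-5-[(3-methylbut-2-en-1-yl)oxy]chroman-4-one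
Conditions: PPh3, DIAD, THF, 0 °C → rt
Reagents that add atoms: none
Why: Mitsunobu etherification alkylates the hydrogen-bonded but sufficiently acidic C5 phenol under neutral conditions, which avoids base-induced opening of ring B.

Step 6
Reactants: 9 (2R,3R)-7-methoxy-2,3-dimethyl-5-[(3-methylbut-2-en-1-yl)oxy]chroman-4-one
Product: 12 (2R,3R)-5-hydroxy-7-methoxy-2,3-dimethyl-8-(3-methylbut-2-en-1-yl)chroman-4-one, via ortho-dienone 10 (not isolated), via para-dienone 11 (not isolated)
Conditions: tris(6,6,7,7,8,8,8-heptafluoro-2,2-dimethyloctane-3,5-dionato)europium, Eu(fod)3 (0.1 equiv), CHCl3, 60 °C, sealed tube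
Reagents that add atoms: none
Why: Lewis-acid-accelerated aromatic Claisen rearrangement to C6, Cope rearrangement to C8 and enolisation (para-Claisen–Cope) should move the prenyl group with normal connectivity to the position para to O5, as is known for 5-prenyloxy flavanones.

Step 7
Reactants: 12 (2R,3R)-5-hydroxy-7-methoxy-2,3-dimethyl-8-(3-methylbut-2-en-1-yl)chroman-4-one; 13 (E)-oct-2-enal
Product: 16 (4R,8R,9R)-5-methoxy-8,9-dimethyl-6-(3-methylbut-2-en-1-yl)-4-pentyl-3,4,8,9-tetrahydro-2H,10H-pyrano[2,3-f]chromene-2,10-dione, via unsaturated acyl azolium 14 (not isolated), via adduct acyl azolium 15 (not isolated)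
Conditions: (5aS,10bR)-2-mesityl-5a,10b-dihydro-4H,6H-indeno[2,1-b][1,2,4]triazolo[4,3-d][1,4]oxazin-2-ium chloride (0.1 equiv), 3,3',5,5'-tetra-tert-butyl-4,4'-diphenoquinone (1.2 equiv), i-Pr2NEt (0.5 equiv), 4 Å MS, toluene, rt
Reagents that add atoms: none
Why: Proposed new method: the carbene adds to enal 13, the diphenoquinone oxidises the Breslow intermediate to the (E)-unsaturated acyl azolium 14, the phenoxide of 12 adds through C6 to its β-carbon (directly, or by reversible O-addition at the acyl carbon followed by a [3,3] shift), and protonation of the resulting enolate gives acyl azolium 15, whose acyl group is captured by O5 with release of the carbene. The closest known reaction type is the carbene-catalysed oxidative [3+3] annulation of enals with 2-naphthols and 1,3-dicarbonyl compounds to 4-substituted dihydrocoumarins and dihydropyranones; new here is a ketone-chelated, fully substituted monocyclic phenol as the C,O-bis-nucleophile. Ring C closes by 6-exo-trig acyl substitution at the acyl azolium carbon, an irreversible step that should also draw any reversibly formed aryl ester (O-acylation product) back through 14. The new benzylic centre is under catalyst control alone: the fused indane shields one face of the planar acyl azolium so that C6 adds to the other face of the β-carbon, the ring B stereocentres being too remote to interfere. Site selectivity is secured by the substrate, since C6 is the only unsubstituted carbon of ring A and lies ortho to the only free hydroxyl, while attack through the prenylated C8 would give a dearomatised adduct that cannot lactonise and should revert. C- over O-selectivity rests on the reversibility of O-acylation for this acidic, chelated phenol and is the point that has to be proven.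

Step 8
Reactants: 16 (4R,8R,9R)-5-methoxy-8,9-dimethyl-6-(3-methylbut-2-en-1-yl)-4-pentyl-3,4,8,9-tetrahydro-2H,10H-pyrano[2,3-f]chromene-2,10-dione
Product: 17 (3R)-3-[(2R,3R)-5-hydroxy-7-methoxy-2,3-dimethyl-8-(3-methylbut-2-en-1-yl)-4-oxochroman-6-yl]octanoic acid
Conditions: LiOH·H2O (3 equiv), THF/H2O 3:1, 0 °C → rt; then 1 M HCl to pH 3, 0 °C
Reagents that add atoms: lithium hydroxide, [Li+].[OH-]
Why: Saponification of the aryl lactone (an activated ester) frees the C5 phenol and the acid; the phenoxide formed deactivates the C4 ketone towards enolisation so that C2, C3 and the benzylic centre should stay untouched, and the ketone-chelated C5–OH should not relactonise on cold acidification.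

**Compound list**

1 | 1,3,5-trimethoxybenzene | COc1cc(OC)cc(OC)c1 | starting material
2 | tigloyl chloride, (E)-2-methylbut-2-enoyl chloride | C/C=C(\C)C(=O)Cl | starting material
3 | (E)-2-methyl-1-(2,4,6-trimethoxyphenyl)but-2-en-1-one | C/C=C(\C)C(=O)c1c(OC)cc(OC)cc1OC | intermediate
4 | (E)-1-(2-hydroxy-4,6-dimethoxyphenyl)-2-methylbut-2-en-1-one | C/C=C(\C)C(=O)c1c(O)cc(OC)cc1OC | intermediate
5 | (2R,3S)-5,7-dimethoxy-2,3-dimethylchroman-4-one (cis) | COc1cc(OC)c2c(c1)O[C@H](C)[C@H](C)C2=O | intermediate (not isolated)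
6 | (2R,3R)-5,7-dimethoxy-2,3-dimethylchroman-4-one (trans) | COc1cc(OC)c2c(c1)O[C@H](C)[C@@H](C)C2=O | intermediate
7 | (2R,3R)-5-hydroxy-7-methoxy-2,3-dimethylchroman-4-one | COc1cc(O)c2c(c1)O[C@H](C)[C@@H](C)C2=O | intermediate
8 | 3-methylbut-2-en-1-ol | CC(C)=CCO | starting material
9 | (2R,3R)-7-methoxy-2,3-dimethyl-5-[(3-methylbut-2-en-1-yl)oxy]chroman-4-one | COc1cc(OCC=C(C)C)c2c(c1)O[C@H](C)[C@@H](C)C2=O | intermediate
10 | (2R,3R)-7-methoxy-2,3-dimethyl-6-(2-methylbut-3-en-2-yl)-2,3-dihydro-4H-chromene-4,5(6H)-dione (ortho-dienone, C6 unassigned) | C=CC(C)(C)C1C(OC)=CC2=C(C1=O)C(=O)[C@H](C)[C@@H](C)O2 | intermediate (not isolated)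
11 | (2R,3R)-7-methoxy-2,3-dimethyl-8-(3-methylbut-2-en-1-yl)-2,3-dihydro-4H-chromene-4,5(8H)-dione (para-dienone, C8 unassigned) | CC(C)=CCC1C(OC)=CC(=O)C2=C1O[C@H](C)[C@@H](C)C2=O | intermediate (not isolated)
12 | (2R,3R)-5-hydroxy-7-methoxy-2,3-dimethyl-8-(3-methylbut-2-en-1-yl)chroman-4-one | COc1cc(O)c2c(c1CC=C(C)C)O[C@H](C)[C@@H](C)C2=O | intermediate
13 | (E)-oct-2-enal | CCCCC/C=C/C=O | starting material
14 | (5aS,10bR)-2-mesityl-1-[(E)-oct-2-enoyl]-5a,10b-dihydro-4H,6H-indeno[2,1-b][1,2,4]triazolo[4,3-d][1,4]oxazin-2-ium chloride | CCCCC/C=C/C(=O)c1[n+](-c2c(C)cc(C)cc2C)nc2n1[C@@H]1c3ccccc3C[C@@H]1OC2.[Cl-] | intermediate (not isolated)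
15 | (5aS,10bR)-1-{(3R)-3-[(2R,3R)-5-hydroxy-7-methoxy-2,3-dimethyl-8-(3-methylbut-2-en-1-yl)-4-oxochroman-6-yl]octanoyl}-2-mesityl-5a,10b-dihydro-4H,6H-indeno[2,1-b][1,2,4]triazolo[4,3-d][1,4]oxazin-2-ium chloride | CCCCC[C@H](CC(=O)c1[n+](-c2c(C)cc(C)cc2C)nc2n1[C@@H]1c3ccccc3C[C@@H]1OC2)c1c(O)c2c(c(CC=C(C)C)c1OC)O[C@H](C)[C@@H](C)C2=O.[Cl-] | intermediate (not isolated)
16 | (4R,8R,9R)-5-methoxy-8,9-dimethyl-6-(3-methylbut-2-en-1-yl)-4-pentyl-3,4,8,9-tetrahydro-2H,10H-pyrano[2,3-f]chromene-2,10-dione | CCCCC[C@@H]1CC(=O)Oc2c1c(OC)c(CC=C(C)C)c1O[C@H](C)[C@@H](C)C(=O)c21 | intermediate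
17 | (3R)-3-[(2R,3R)-5-hydroxy-7-methoxy-2,3-dimethyl-8-(3-methylbut-2-en-1-yl)-4-oxochroman-6-yl]octanoic acid | CCCCC[C@H](CC(=O)O)c1c(O)c2c(c(CC=C(C)C)c1OC)O[C@H](C)[C@@H](C)C2=O | target

**Step count and risks**

Total steps: 8. Longest linear sequence: 8 steps (1 → 17).

Steps most likely to fail:

1. Step 7 (labelled step). The chelated phenol may be too weak a carbon nucleophile, the reaction may stop at the O-acyl ester, or facial selectivity may be poor. Fallback with reversed polarity, setting out from 12: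
   - Iodination at C6 (NIS, DMF, 0 °C) should give (2R,3R)-5-hydroxy-6-iodo-7-methoxy-2,3-dimethyl-8-(3-methylbut-2-en-1-yl)chroman-4-one F1.
   - Separately, copper-catalysed syn-borylation of commercial methyl oct-2-ynoate (B2pin2, CuCl, NaOt-Bu, xantphos, MeOH, THF) should give methyl (Z)-3-(4,4,5,5-tetramethyl-1,3,2-dioxaborolan-2-yl)oct-2-enoate F2.
   - Suzuki–Miyaura coupling of F1 with F2 (Pd(OAc)2, SPhos, K3PO4, toluene/H2O, 80 °C) would give methyl (E)-3-[(2R,3R)-5-hydroxy-7-methoxy-2,3-dimethyl-8-(3-methylbut-2-en-1-yl)-4-oxochroman-6-yl]oct-2-enoate F3.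
   - Saponification (LiOH, THF/H2O) would give (E)-3-[(2R,3R)-5-hydroxy-7-methoxy-2,3-dimethyl-8-(3-methylbut-2-en-1-yl)-4-oxochroman-6-yl]oct-2-enoic acid F4.
   - Carboxylate-directed asymmetric hydrogenation of this β,β-disubstituted acrylic acid with Ru(OAc)2(binap) (the binap antipode that delivers the (R) centre; H2, MeOH) should leave the prenyl alkene and the ketone alone and comes back to the route at 17.

2. Step 6. The sigmatropic relay may stop at the ortho stage (6-(1,1-dimethylallyl) isomer), or the allyl ether may simply be cleaved. Fallback by cross-coupling, setting out from 6: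
   - Iodination (I2, CF3CO2Ag, CH2Cl2, 0 °C), expected at C8 while O5 is methylated, should give (2R,3R)-8-iodo-5,7-dimethoxy-2,3-dimethylchroman-4-one F5.
   - Stille coupling with tributyl(3-methylbut-2-en-1-yl)stannane (Pd(PPh3)4, DMF, 90 °C) would give (2R,3R)-5,7-dimethoxy-2,3-dimethyl-8-(3-methylbut-2-en-1-yl)chroman-4-one F6.
   - Chelation-directed cleavage of the 5-methoxy group (BCl3, CH2Cl2, −78 °C) comes back to the route at 12.

3. Step 3. The ion-pair-controlled ring closure may give insufficient enantiomeric purity, or C2 may erode through ring opening during the acid stage. Fallback taking C2 from the chiral pool, setting out from 1: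
   - Fráter–Seebach methylation of ethyl (S)-3-hydroxybutanoate (LDA, MeI, THF) gives ethyl (2S,3S)-3-hydroxy-2-methylbutanoate F7.
   - Amide formation (MeNHOMe·HCl, i-PrMgCl, THF) gives (2S,3S)-3-hydroxy-N-methoxy-N,2-dimethylbutanamide F8.
   - Ortho-lithiation of 1 (n-BuLi, TMEDA, THF, 0 °C) gives 2,4,6-trimethoxyphenyllithium F9, which is added in excess to F8 at −78 °C to give (2S,3S)-3-hydroxy-2-methyl-1-(2,4,6-trimethoxyphenyl)butan-1-one F10.
   - BCl3 (CH2Cl2, −78 → 0 °C) unmasks one ortho phenol to give (2S,3S)-3-hydroxy-1-(2-hydroxy-4,6-dimethoxyphenyl)-2-methylbutan-1-one F11.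
   - Mitsunobu ring closure (PPh3, DIAD, THF), with inversion at the carbinol carbon, comes back to the route at 5, which the acid stage of step 3 converts into 6.

Further compounds
F1 | step 7 | (2R,3R)-5-hydroxy-6-iodo-7-methoxy-2,3-dimethyl-8-(3-methylbut-2-en-1-yl)chroman-4-one | COc1c(I)c(O)c2c(c1CC=C(C)C)O[C@H](C)[C@@H](C)C2=O
F2 | step 7 | methyl (Z)-3-(4,4,5,5-tetramethyl-1,3,2-dioxaborolan-2-yl)oct-2-enoate | CCCCC/C(=C\C(=O)OC)B1OC(C)(C)C(C)(C)O1
F3 | step 7 | methyl (E)-3-[(2R,3R)-5-hydroxy-7-methoxy-2,3-dimethyl-8-(3-methylbut-2-en-1-yl)-4-oxochroman-6-yl]oct-2-enoate | CCCCC/C(=C\C(=O)OC)c1c(O)c2c(c(CC=C(C)C)c1OC)O[C@H](C)[C@@H](C)C2=O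
F4 | step 7 | (E)-3-[(2R,3R)-5-hydroxy-7-methoxy-2,3-dimethyl-8-(3-methylbut-2-en-1-yl)-4-oxochroman-6-yl]oct-2-enoic acid | CCCCC/C(=C\C(=O)O)c1c(O)c2c(c(CC=C(C)C)c1OC)O[C@H](C)[C@@H](C)C2=O
F5 | step 6 | (2R,3R)-8-iodo-5,7-dimethoxy-2,3-dimethylchroman-4-one | COc1cc(OC)c2c(c1I)O[C@H](C)[C@@H](C)C2=O
F6 | step 6 | (2R,3R)-5,7-dimethoxy-2,3-dimethyl-8-(3-methylbut-2-en-1-yl)chroman-4-one | COc1cc(OC)c2c(c1CC=C(C)C)O[C@H](C)[C@@H](C)C2=O
F7 | step 3 | ethyl (2S,3S)-3-hydroxy-2-methylbutanoate | C[C@H](O)[C@H](C)C(=O)OCC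
F8 | step 3 | (2S,3S)-3-hydroxy-N-methoxy-N,2-dimethylbutanamide | C[C@H](O)[C@H](C)C(=O)N(C)OC
F9 | step 3 | 2,4,6-trimethoxyphenyllithium | [Li]c1c(OC)cc(OC)cc1OC
F10 | step 3 | (2S,3S)-3-hydroxy-2-methyl-1-(2,4,6-trimethoxyphenyl)butan-1-one | C[C@H](O)[C@H](C)C(=O)c1c(OC)cc(OC)cc1OC
F11 | step 3 | (2S,3S)-3-hydroxy-1-(2-hydroxy-4,6-dimethoxyphenyl)-2-methylbutan-1-one | C[C@H](O)[C@H](C)C(=O)c1c(O)cc(OC)cc1OC
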